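The target is cut at C13–C14 into a butenolide aldehyde and a labdane core, and the core is unravelled to an open (E,E)-triene methyl ketone whose only stereocentre is the C6 silyloxy carbon. One bromonium-triggered cascade closes ring A, ring B and the C8–O–C13 dihydropyran and sets C5, C10, C9 and C8 from C6. The step exploits the 6α-oxygen of ring B: allylic to C5=C10 in the chain, it must sit equatorial in the chair fold, and in the decalin it lies peri to the 4α-methyl C18, which it later oxidises by 1,5-hydrogen transfer; the 8α-O/C13 ketone pair terminates the cascade.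

Key step: step 6

Remark: labdane numbering is used for the core (C16 = the carbon on C13 that ends as the exo-methylene, C17 = methyl on C8, C18 = 4α carbon, C19 = 4β methyl, C20 = methyl on C10).
Remark: geranial is taken as the isomerically pure (E)-aldehyde.
Remark: where a catalyst or ligand antipode is named only by its outcome, the antipode that gives the stated configuration is used.

**Route**

Step 1
Reactants: 1 geranial; 2 allenylboronic acid pinacol ester
Product: 3 (4S,5E)-6,10-dimethylundeca-5,9-dien-1-yn-4-ol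
Conditions: (S)-TRIP phosphoric acid (10 mol%; antipode that gives the 4S alcohol), 4 Å MS, toluene, 0 °C
Reagents that add atoms: none
Why: Chiral phosphoric acid-catalysed propargylboration of the enal runs through a closed six-membered SE2′ transition state in which the catalyst activates the boronate and shields one aldehyde face, so the allenyl group is delivered with transposition and sets the future C6 carbinol as S.

Step 2
Reactants: 3 (4S,5E)-6,10-dimethylundeca-5,9-dien-1-yn-4-ol
Product: 4 (4S,5E)-4-(tert-butyldimethylsilyloxy)-6,10-dimethylundeca-5,9-dien-1-yne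
Conditions: TBSCl, imidazole, DMF, rt
Reagents that add atoms: tert-butyldimethylsilyl chloride, CC(C)(C)[Si](C)(C)Cl
Why: Silylation of the secondary allylic alcohol gives an ether that withstands the organometallic steps and cannot act as a nucleophile or leaving group in the cyclisation.

Step 3
Reactants: 4 (4S,5E)-4-(tert-butyldimethylsilyloxy)-6,10-dimethylundeca-5,9-dien-1-yne
Product: 6 (1E,4S,5E)-4-(tert-butyldimethylsilyloxy)-1-iodo-2,6,10-trimethylundeca-1,5,9-triene, via vinylalane 5 (not isolated)
Conditions: Me3Al, Cp2ZrCl2 (20 mol%), H2O (1 equiv), CH2Cl2, −20 °C; then I2, THF, −30 → 0 °C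
Reagents that add atoms: trimethylaluminium, C[Al](C)C; iodine, II
Why: Zirconium-catalysed carboalumination adds methyl (C17) and aluminium syn across the terminal alkyne with methyl on the internal carbon, and iodinolysis of the C–Al bond with retention gives the E iodide while the trisubstituted alkenes stay inert.

Step 4
Reactants: 6 (1E,4S,5E)-4-(tert-butyldimethylsilyloxy)-1-iodo-2,6,10-trimethylundeca-1,5,9-triene; 7 2-(2-bromoethyl)-2-methyl-1,3-dioxolane
Product: 9 (5E,8S,9E)-8-(tert-butyldimethylsilyloxy)-6,10,14-trimethylpentadeca-5,9,13-trien-2-one ethylene ketal, via alkylzinc bromide 8 (not isolated)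
Conditions: 7, Zn dust, LiCl, THF, 40 °C; then 6, Pd(dppf)Cl2 (5 mol%), THF/NMP, 50 °C
Reagents that add atoms: none
Why: Zinc insertion into the primary bromide and Negishi sp2–sp3 coupling form the C9–C11 bond with retention of the E geometry, the ketal keeping the ketone out of the organometallic chemistry.

Step 5
Reactants: 9 (5E,8S,9E)-8-(tert-butyldimethylsilyloxy)-6,10,14-trimethylpentadeca-5,9,13-trien-2-one ethylene ketal
Product: 10 (5E,8S,9E)-8-(tert-butyldimethylsilyloxy)-6,10,14-trimethylpentadeca-5,9,13-trien-2-one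
Conditions: PPTS (cat.), acetone/H2O, 45 °C
Reagents that add atoms: water, O
Why: Mild acid-catalysed acetal hydrolysis frees the methyl ketone under conditions that the secondary TBS ether and the trisubstituted alkenes tolerate.

Step 6
Reactants: 10 (5E,8S,9E)-8-(tert-butyldimethylsilyloxy)-6,10,14-trimethylpentadeca-5,9,13-trien-2-one
Product: 11 3β-bromo-6α-(tert-butyldimethylsilyloxy)-8α,13-epoxy-14,15-dinorlabd-12-ene
Conditions: bromodiethylsulfonium bromopentachloroantimonate (BDSB, 1.1 equiv), MeNO2, −25 °C, 5 min; aq. NaHCO3/Na2SO3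
Reagents that add atoms: bromodiethylsulfonium bromopentachloroantimonate, CC[S+](Br)CC.Cl[Sb-](Cl)(Cl)(Cl)(Cl)Br
Why: Proposed new method: the sulfonium salt transfers Br+ to the terminal C3=C4 alkene and the bromonium ion is opened in a cation–olefin cascade in which C5 attacks C4, C9 attacks C10, the ketone oxygen attacks C8 and the oxocarbenium ion loses H12 to give the enol ether; the closest known reactions are bromonium-induced cyclisations of farnesyl-type polyenes with heteroatom termination and the acid-induced closure of farnesylacetone to the same 8,13-epoxy enol ether, and what is untested is an allylic silyloxy stereocentre inside the chain as the only control element. Ring A closes 6-endo through a chair, ring B closes 6-endo through a second chair, and the dihydropyran closes by six-membered capture of the tertiary C8 cation by the carbonyl oxygen anti to the new C9–C10 bond. Anti addition across the two E alkenes fixes the trans ring fusion (C5, C10) and the C9/C8 relationship (side chain β, oxygen 8α), bromine ends equatorial at C3, and the absolute sense of folding is set by C6, because A(1,3) strain with the C20 methyl and the syn-axial clash with C19 and C20 leave only the fold with the silyloxy group equatorial (6α). The step needs site selectivity of Br+ for C3=C4 and facial selectivity of the fold; the first rests on the accessibility of the isopropylidene and the inductive deactivation of C5=C10 by the allylic oxygen, the second on the equatorial preference at C6. With no protic or oxophilic Lewis acid present the allylic silyl ether should not ionise.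

Step 7
Reactants: 11 3β-bromo-6α-(tert-butyldimethylsilyloxy)-8α,13-epoxy-14,15-dinorlabd-12-ene
Product: 12 6α-(tert-butyldimethylsilyloxy)-8α,13-epoxy-14,15-dinorlabd-12-ene
Conditions: Bu3SnH, AIBN (cat.), toluene, 90 °C
Reagents that add atoms: none
Why: Radical chain dehalogenation with tin hydride removes the C3 bromine and its stereocentre without touching the enol ether or the silyl ether.

Step 8
Reactants: 12 6α-(tert-butyldimethylsilyloxy)-8α,13-epoxy-14,15-dinorlabd-12-ene
Product: 13 (13S)-6α-(tert-butyldimethylsilyloxy)-13-methoxy-8α,13-epoxy-14,15-dinorlabdane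
Conditions: MeOH, PPTS (cat.), 0 °C → rt; Et3N quench
Reagents that add atoms: methanol, CO
Why: Acid-catalysed addition of methanol to the enol ether through the cyclic oxocarbenium ion gives the mixed ketal under thermodynamic control, the anomeric effect and the avoidance of a methyl/methyl 1,3-diaxial contact with C17 placing OMe axial (13S, a transient centre), and any exocyclic enol ether isomer converges on the same ketal.

Step 9
Reactants: 13 (13S)-6α-(tert-butyldimethylsilyloxy)-13-methoxy-8α,13-epoxy-14,15-dinorlabdane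
Product: 14 (13S)-13-methoxy-8α,13-epoxy-14,15-dinorlabdan-6α-ol
Conditions: TBAF, THF, 50 °C; aqueous work-up
Reagents that add atoms: none
Why: Fluoride-induced desilylation frees the hindered 6α-alcohol while the base-stable ketal is unaffected.

Step 10
Reactants: 14 (13S)-13-methoxy-8α,13-epoxy-14,15-dinorlabdan-6α-ol
Product: 15 (13S)-13-methoxy-6α,18:8α,13-diepoxy-14,15-dinorlabdane
Conditions: PhI(OAc)2, I2, NaHCO3, cyclohexane/CH2Cl2, hν (tungsten lamp), rt
Reagents that add atoms: none
Why: In this hypoiodite reaction light cleaves the O–I bond, the 6α-alkoxy radical abstracts hydrogen through a six-membered transition state from the peri 4α-methyl (the only C–H within reach, since the 4β-methyl and C20 lie on the other face), and the resulting C18 iodide is displaced by the 6-oxygen to close the oxolane, which makes C4 a defined stereocentre.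

Step 11
Reactants: 15 (13S)-13-methoxy-6α,18:8α,13-diepoxy-14,15-dinorlabdane
Product: 17 8α-hydroxy-13-oxo-14,15-dinorlabdan-18,6α-olide, via lactone methyl ketal 16 (not isolated)
Conditions: RuCl3·xH2O (5 mol%), NaIO4, CCl4/MeCN/H2O, rt; then 1 M HCl, rt
Reagents that add atoms: sodium periodate, [Na+].[O-]I(=O)(=O)=O; water, O
Why: Catalytic RuO4 oxidation of the ether converts the unhindered methylene C18 (the C6 methine is shielded by C19 and C20) into the γ-lactone, and the aqueous acid then hydrolyses the mixed ketal to the open 8-hydroxy 13-ketone without touching a stereocentre.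

Step 12
Reactants: 17 8α-hydroxy-13-oxo-14,15-dinorlabdan-18,6α-olide
Product: 19 methyl 6α,8α-dihydroxy-13-oxo-14,15-dinorlabdan-18-oate, via potassium carboxylate 18 (not isolated)
Conditions: KOH (1.1 equiv), MeOH/H2O, 60 °C; evaporate; then MeI, DMF, 0 °C → rt
Reagents that add atoms: potassium hydroxide, [K+].[OH-]; iodomethane, CI
Why: Saponification opens the γ-lactone at the acyl carbon (C6–O intact, configuration retained) and SN2 O-methylation of the carboxylate gives the ester without passing through the free hydroxy acid, which would relactonise.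

Step 13
Reactants: 19 methyl 6α,8α-dihydroxy-13-oxo-14,15-dinorlabdan-18-oate
Product: 20 methyl 13-oxo-6α,8α-bis(triethylsilyloxy)-14,15-dinorlabdan-18-oate
Conditions: TESOTf, 2,6-lutidine, CH2Cl2, −78 → 0 °C
Reagents that add atoms: triethylsilyl trifluoromethanesulfonate, CC[Si](CC)(CC)OS(=O)(=O)C(F)(F)F
Why: Silylation with the silyl triflate and a hindered base caps both the hindered secondary and the tertiary alcohol, which blocks relactonisation and hemiketal formation, and any silyl enol ether of the ketone is hydrolysed on work-up.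

Step 14
Reactants: 20 methyl 13-oxo-6α,8α-bis(triethylsilyloxy)-14,15-dinorlabdan-18-oate
Product: 22 methyl 6α,8α-bis(triethylsilyloxy)-13-(trifluoromethylsulfonyloxy)-14,15-dinorlabd-13(16)-en-18-oate, via potassium enolate 21 (not isolated)
Conditions: KHMDS, THF, −78 °C; then N-(5-chloro-2-pyridyl)triflimide, −78 °C
Reagents that add atoms: N-(5-chloropyridin-2-yl)bis(trifluoromethanesulfonyl)imide, FC(F)(F)S(=O)(=O)N(c1ccc(Cl)cn1)S(=O)(=O)C(F)(F)F
Why: Kinetic enolisation of the methyl ketone on the methyl side with a bulky amide base and O-sulfonylation of the less substituted enolate give the 1,1-disubstituted alkenyl triflate, the ester having no α-hydrogen.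

Step 15
Reactants: 23 3-(tert-butyldimethylsilyloxy)propanal; 24 methyl propiolate
Product: 25 methyl (4S)-6-(tert-butyldimethylsilyloxy)-4-hydroxyhex-2-ynoate
Conditions: Me2Zn, ProPhenol (10 mol%; antipode that gives the 4S carbinol), Ph3PO (20 mol%), toluene, 0 °C
Reagents that add atoms: none
Why: In the zinc/ProPhenol-catalysed asymmetric alkynylation the dinuclear zinc complex holds the zinc acetylide and the aldehyde and delivers the alkyne to one carbonyl face, which sets the future butenolide carbinol as S.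

Step 16
Reactants: 25 methyl (4S)-6-(tert-butyldimethylsilyloxy)-4-hydroxyhex-2-ynoate
Product: 27 (5S)-5-[2-(tert-butyldimethylsilyloxy)ethyl]-4-methylfuran-2(5H)-one, via Z-hydroxy enoate 26 (not isolated)
Conditions: Me2CuLi (2.5 equiv), THF, −78 °C; aq. NH4Cl, → rt
Reagents that add atoms: lithium dimethylcuprate, [Li+].C[Cu-]C
Why: Syn carbocupration (conjugate addition) of the ynoate puts methyl on the β-carbon and gives the Z enoate, whose cis γ-oxygen lactonises to the butenolide without involving the carbinol centre.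

Step 17
Reactants: 27 (5S)-5-[2-(tert-butyldimethylsilyloxy)ethyl]-4-methylfuran-2(5H)-one
Product: 28 (5S)-5-(2-hydroxyethyl)-4-methylfuran-2(5H)-one
Conditions: HF·pyridine, THF, 0 °C → rt
Reagents that add atoms: none
Why: Acidic fluoride desilylation removes the primary TBS group without the base that would epimerise the γ-carbon or trigger oxa-Michael closure.

Step 18
Reactants: 28 (5S)-5-(2-hydroxyethyl)-4-methylfuran-2(5H)-one
Product: 29 2-[(2S)-3-methyl-5-oxo-2,5-dihydrofuran-2-yl]acetaldehyde
Conditions: Dess–Martin periodinane, CH2Cl2, 0 °C → rt; used crude at once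
Reagents that add atoms: none
Why: Dess–Martin oxidation gives the aldehyde under non-basic conditions, which avoids β-elimination of the lactone oxygen.

Step 19
Reactants: 22 methyl 6α,8α-bis(triethylsilyloxy)-13-(trifluoromethylsulfonyloxy)-14,15-dinorlabd-13(16)-en-18-oate; 29 2-[(2S)-3-methyl-5-oxo-2,5-dihydrofuran-2-yl]acetaldehyde
Product: 30 methyl (14R)-14-hydroxy-15-[(2S)-3-methyl-5-oxo-2,5-dihydrofuran-2-yl]-6α,8α-bis(triethylsilyloxy)labd-13(16)-en-18-oate
Conditions: CrCl2, chiral oxazoline–sulfonamide ligand (antipode that gives 14R), Et3N, THF, rt; then NiCl2 (cat.), 22, 29 (1.5 equiv), rt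
Reagents that add atoms: none
Why: In this Nozaki–Hiyama–Kishi coupling nickel inserts into the C–OTf bond, the alkenyl group passes to chromium(III) and adds to the aldehyde inside the chiral sulfonamide ligand sphere, which selects the aldehyde face to give the 14R alcohol, and the non-basic organochromium tolerates the ester, the butenolide and the β-acyloxy aldehyde.

Step 20
Reactants: 30 methyl (14R)-14-hydroxy-15-[(2S)-3-methyl-5-oxo-2,5-dihydrofuran-2-yl]-6α,8α-bis(triethylsilyloxy)labd-13(16)-en-18-oate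
Product: 32 methyl (14S)-14-hydroperoxy-15-[(2S)-3-methyl-5-oxo-2,5-dihydrofuran-2-yl]-6α,8α-bis(triethylsilyloxy)labd-13(16)-en-18-oate, via allylic mesylate 31 (not isolated)
Conditions: Ms2O (1.1 equiv), Et3N (1.3 equiv), CH2Cl2, −40 °C; then anhydrous H2O2 in Et2O (excess), −40 → −10 °C
Reagents that add atoms: hydrogen peroxide, OO
Why: Sulfonylation followed by SN2 displacement of the allylic mesylate by the α-effect nucleophile H2O2 inverts C14 (14R to 14S), and low temperature with no halide or Lewis acid present disfavours ionisation and SN2′ attack.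

Step 21
Reactants: 32 methyl (14S)-14-hydroperoxy-15-[(2S)-3-methyl-5-oxo-2,5-dihydrofuran-2-yl]-6α,8α-bis(triethylsilyloxy)labd-13(16)-en-18-oate
Product: 33 methyl (14S)-14-hydroperoxy-6α,8α-dihydroxy-15-[(2S)-3-methyl-5-oxo-2,5-dihydrofuran-2-yl]labd-13(16)-en-18-oate (CNP0324515.1)
Conditions: HF·pyridine, pyridine, THF, 0 °C → rt
Reagents that add atoms: none
Why: Buffered HF·pyridine desilylation cleaves both triethylsilyl ethers while the hydroperoxide, the butenolide and the methyl ester are stable to it.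

**Compound list**

1 | geranial, (2E)-3,7-dimethylocta-2,6-dienal | CC(C)=CCC/C(C)=C/C=O | starting material
2 | allenylboronic acid pinacol ester | C=C=CB1OC(C)(C)C(C)(C)O1 | starting material
3 | (4S,5E)-6,10-dimethylundeca-5,9-dien-1-yn-4-ol | CC(C)=CCC/C(C)=C/[C@@H](O)CC#C | intermediate
4 | (4S,5E)-4-(tert-butyldimethylsilyloxy)-6,10-dimethylundeca-5,9-dien-1-yne | CC(C)=CCC/C(C)=C/[C@@H](O[Si](C)(C)C(C)(C)C)CC#C | intermediate
5 | (E)-alkenyldimethylalane from 4 (Al on C1, new methyl on C2), not isolated | CC(C)=CCC/C(C)=C/[C@@H](O[Si](C)(C)C(C)(C)C)C/C(C)=C/[Al](C)C | intermediate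
6 | (1E,4S,5E)-4-(tert-butyldimethylsilyloxy)-1-iodo-2,6,10-trimethylundeca-1,5,9-triene | CC(C)=CCC/C(C)=C/[C@@H](O[Si](C)(C)C(C)(C)C)C/C(C)=C/I | intermediate
7 | 2-(2-bromoethyl)-2-methyl-1,3-dioxolane | CC1(CCBr)OCCO1 | starting material
8 | [2-(2-methyl-1,3-dioxolan-2-yl)ethyl]zinc bromide, not isolated | CC1(CC[Zn]Br)OCCO1 | intermediate
9 | ethylene ketal of 10 | CC(C)=CCC/C(C)=C/[C@@H](O[Si](C)(C)C(C)(C)C)C/C(C)=C/CCC1(C)OCCO1 | intermediate
10 | (5E,8S,9E)-8-(tert-butyldimethylsilyloxy)-6,10,14-trimethylpentadeca-5,9,13-trien-2-one | CC(C)=CCC/C(C)=C/[C@@H](O[Si](C)(C)C(C)(C)C)C/C(C)=C/CCC(C)=O | intermediate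
11 | 3β-bromo-6α-(tert-butyldimethylsilyloxy)-8α,13-epoxy-14,15-dinorlabd-12-ene | CC1=CC[C@@H]2[C@@]3(C)CC[C@H](Br)C(C)(C)[C@@H]3[C@@H](O[Si](C)(C)C(C)(C)C)C[C@@]2(C)O1 | intermediate
12 | 6α-(tert-butyldimethylsilyloxy)-8α,13-epoxy-14,15-dinorlabd-12-ene | CC1=CC[C@@H]2[C@@]3(C)CCCC(C)(C)[C@@H]3[C@@H](O[Si](C)(C)C(C)(C)C)C[C@@]2(C)O1 | intermediate
13 | (13S)-6α-(tert-butyldimethylsilyloxy)-13-methoxy-8α,13-epoxy-14,15-dinorlabdane (OMe axial) | CO[C@]1(C)CC[C@@H]2[C@@]3(C)CCCC(C)(C)[C@@H]3[C@@H](O[Si](C)(C)C(C)(C)C)C[C@@]2(C)O1 | intermediate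
14 | (13S)-13-methoxy-8α,13-epoxy-14,15-dinorlabdan-6α-ol | CO[C@]1(C)CC[C@@H]2[C@@]3(C)CCCC(C)(C)[C@@H]3[C@@H](O)C[C@@]2(C)O1 | intermediate
15 | (13S)-13-methoxy-6α,18:8α,13-diepoxy-14,15-dinorlabdane | CO[C@]1(C)CC[C@@H]2[C@@]3(C)CCC[C@@](C)(CO4)[C@@H]3[C@@H]4C[C@@]2(C)O1 | intermediate
16 | (13S)-13-methoxy-8α,13-epoxy-14,15-dinorlabdan-18,6α-olide, not isolated | CO[C@]1(C)CC[C@@H]2[C@@]3(C)CCC[C@@](C)(C(=O)O4)[C@@H]3[C@@H]4C[C@@]2(C)O1 | intermediate
17 | 8α-hydroxy-13-oxo-14,15-dinorlabdan-18,6α-olide | CC(=O)CC[C@@H]1[C@@]2(C)CCC[C@@](C)(C(=O)O3)[C@@H]2[C@@H]3C[C@@]1(C)O | intermediate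
18 | potassium 6α,8α-dihydroxy-13-oxo-14,15-dinorlabdan-18-oate, not isolated | CC(=O)CC[C@@H]1[C@@]2(C)CCC[C@@](C)(C(=O)[O-])[C@@H]2[C@@H](O)C[C@@]1(C)O.[K+] | intermediate
19 | methyl 6α,8α-dihydroxy-13-oxo-14,15-dinorlabdan-18-oate | CC(=O)CC[C@@H]1[C@@]2(C)CCC[C@@](C)(C(=O)OC)[C@@H]2[C@@H](O)C[C@@]1(C)O | intermediate
20 | methyl 13-oxo-6α,8α-bis(triethylsilyloxy)-14,15-dinorlabdan-18-oate | CC(=O)CC[C@@H]1[C@@]2(C)CCC[C@@](C)(C(=O)OC)[C@@H]2[C@@H](O[Si](CC)(CC)CC)C[C@@]1(C)O[Si](CC)(CC)CC | intermediate
21 | potassium 13(16)-enolate of 20, not isolated | C=C([O-])CC[C@@H]1[C@@]2(C)CCC[C@@](C)(C(=O)OC)[C@@H]2[C@@H](O[Si](CC)(CC)CC)C[C@@]1(C)O[Si](CC)(CC)CC.[K+] | intermediate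
22 | methyl 6α,8α-bis(triethylsilyloxy)-13-(trifluoromethylsulfonyloxy)-14,15-dinorlabd-13(16)-en-18-oate | C=C(OS(=O)(=O)C(F)(F)F)CC[C@@H]1[C@@]2(C)CCC[C@@](C)(C(=O)OC)[C@@H]2[C@@H](O[Si](CC)(CC)CC)C[C@@]1(C)O[Si](CC)(CC)CC | intermediate
23 | 3-(tert-butyldimethylsilyloxy)propanal | O=CCCO[Si](C)(C)C(C)(C)C | starting material
24 | methyl propiolate | C#CC(=O)OC | starting material
25 | methyl (4S)-6-(tert-butyldimethylsilyloxy)-4-hydroxyhex-2-ynoate | CC(C)(C)[Si](C)(C)OCC[C@@H](C#CC(=O)OC)O | intermediate
26 | methyl (2Z,4S)-6-(tert-butyldimethylsilyloxy)-4-hydroxy-3-methylhex-2-enoate, not isolated | CC(C)(C)[Si](C)(C)OCC[C@H](O)/C(C)=C\C(=O)OC | intermediate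
27 | (5S)-5-[2-(tert-butyldimethylsilyloxy)ethyl]-4-methylfuran-2(5H)-one | CC(C)(C)[Si](C)(C)OCC[C@@H]1OC(=O)C=C1C | intermediate
28 | (5S)-5-(2-hydroxyethyl)-4-methylfuran-2(5H)-one | OCC[C@@H]1OC(=O)C=C1C | intermediate
29 | 2-[(2S)-3-methyl-5-oxo-2,5-dihydrofuran-2-yl]acetaldehyde | O=CC[C@@H]1OC(=O)C=C1C | intermediate
30 | methyl (14R)-14-hydroxy-15-[(2S)-3-methyl-5-oxo-2,5-dihydrofuran-2-yl]-6α,8α-bis(triethylsilyloxy)labd-13(16)-en-18-oate | C=C(CC[C@@H]1[C@@]2(C)CCC[C@@](C)(C(=O)OC)[C@@H]2[C@@H](O[Si](CC)(CC)CC)C[C@@]1(C)O[Si](CC)(CC)CC)[C@@H](C[C@@H]1OC(=O)C=C1C)O | intermediate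
31 | (14R)-14-methanesulfonate of 30, not isolated | C=C(CC[C@@H]1[C@@]2(C)CCC[C@@](C)(C(=O)OC)[C@@H]2[C@@H](O[Si](CC)(CC)CC)C[C@@]1(C)O[Si](CC)(CC)CC)[C@@H](C[C@@H]1OC(=O)C=C1C)OS(C)(=O)=O | intermediate
32 | methyl (14S)-14-hydroperoxy-15-[(2S)-3-methyl-5-oxo-2,5-dihydrofuran-2-yl]-6α,8α-bis(triethylsilyloxy)labd-13(16)-en-18-oate | C=C(CC[C@@H]1[C@@]2(C)CCC[C@@](C)(C(=O)OC)[C@@H]2[C@@H](O[Si](CC)(CC)CC)C[C@@]1(C)O[Si](CC)(CC)CC)[C@H](C[C@@H]1OC(=O)C=C1C)OO | intermediate
33 | methyl (14S)-14-hydroperoxy-6α,8α-dihydroxy-15-[(2S)-3-methyl-5-oxo-2,5-dihydrofuran-2-yl]labd-13(16)-en-18-oate, CNP0324515.1 | C=C(CC[C@@H]1[C@@]2(C)CCC[C@@](C)(C(=O)OC)[C@@H]2[C@@H](O)C[C@@]1(C)O)[C@H](C[C@@H]1OC(=O)C=C1C)OO | target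

**Step count**

Total: 21 steps. Longest linear sequence: 17 steps (steps 1–14 and 19–21). The butenolide branch is steps 15–18.

**Steps most likely to fail**

Step 6 (proposed new method). The allylic C6–O bond may ionise under the antimonate counter-ion before ring A closes, bromonium may be delivered to the C8=C9 alkene, or the facial bias from C6 may be too weak to give one fold. The fallback uses known chemistry and sets out from 10. Mercury(II)-induced cyclisation with oxygen termination (Hg(OTf)2·N,N-dimethylaniline, MeNO2, −20 °C, brine work-up) is established for farnesyl-type polyenes and keto-terminated dienes; it replaces the halonium and its Lewis-acidic counter-ion by a soft, amine-buffered initiator and should give 3β-(chloromercurio)-6α-(tert-butyldimethylsilyloxy)-8α,13-epoxy-14,15-dinorlabd-12-ene F1. Alkaline NaBH4 (aq. NaOH/THF, 0 °C) then replaces mercury by hydrogen. The route is rejoined at 12 and step 7 is no longer needed. The fold is still controlled by C6, so this fallback addresses ionisation and site selectivity, not a weak facial bias.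

Step 20. The allylic mesylate may ionise or be attacked at C16 (SN2′), which would erode the C14 configuration and the regiochemistry, and the secondary hydroperoxide may decompose under residual base or acid. The fallback gives up stereocontrol at C14 for a base-free, pericyclic C–O bond formation and sets out from 30. Mitsunobu reaction with 2-nitrobenzenesulfonylhydrazide (PPh3, DEAD, N-methylmorpholine, −30 °C → rt) should give the N-allylic sulfonylhydrazine F2 (not isolated), which loses sulfinic acid and dinitrogen by retro-ene rearrangement of the allylic diazene to give the transposed (13E)-trisubstituted alkene F3. Sensitised photo-oxygenation (O2, tetraphenylporphyrin, CH2Cl2, hν, −20 °C; Schenck ene reaction with hydrogen abstraction from the C16 methyl on the more crowded side of the alkene) should then give the exo-methylene C14 hydroperoxide as 32 together with its (14R)-epimer F4. Separation by HPLC rejoins the route at 32.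

Step 19. Facial selectivity at C14 may be poor if the ligand is overridden by the bulky core or by the β-stereocentre of the aldehyde, and the β-acyloxy aldehyde may be lost by elimination if the coupling is slow. The fallback moves the stereocontrol from the C–C bond formation to a ketone reduction and sets out from 22 and 29. Ligand-free coupling (CrCl2, cat. NiCl2, DMF, rt) should give 30 mixed with its (14S)-epimer F5. Dess–Martin oxidation of the mixture gives the α-methylene ketone F6. Corey–Bakshi–Shibata reduction ((S)-Me-oxazaborolidine, catecholborane, toluene, −78 °C), with the alkenyl group as the large substituent, returns the 14R alcohol, and the route is rejoined at 30.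

**Further compounds**

F1 | step 6 | 3β-(chloromercurio)-6α-(tert-butyldimethylsilyloxy)-8α,13-epoxy-14,15-dinorlabd-12-ene | CC1=CC[C@@H]2[C@@]3(C)CC[C@H]([Hg]Cl)C(C)(C)[C@@H]3[C@@H](O[Si](C)(C)C(C)(C)C)C[C@@]2(C)O1
F2 | step 20 | methyl (14S)-14-[1-(2-nitrophenylsulfonyl)hydrazinyl]-15-[(2S)-3-methyl-5-oxo-2,5-dihydrofuran-2-yl]-6α,8α-bis(triethylsilyloxy)labd-13(16)-en-18-oate (not isolated) | C=C(CC[C@@H]1[C@@]2(C)CCC[C@@](C)(C(=O)OC)[C@@H]2[C@@H](O[Si](CC)(CC)CC)C[C@@]1(C)O[Si](CC)(CC)CC)[C@H](C[C@@H]1OC(=O)C=C1C)N(N)S(=O)(=O)c1ccccc1[N+](=O)[O-]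
F3 | step 20 | methyl (13E)-15-[(2S)-3-methyl-5-oxo-2,5-dihydrofuran-2-yl]-6α,8α-bis(triethylsilyloxy)labd-13-en-18-oate | C/C(CC[C@@H]1[C@@]2(C)CCC[C@@](C)(C(=O)OC)[C@@H]2[C@@H](O[Si](CC)(CC)CC)C[C@@]1(C)O[Si](CC)(CC)CC)=C\C[C@@H]1OC(=O)C=C1C
F4 | step 20 | methyl (14R)-14-hydroperoxy-15-[(2S)-3-methyl-5-oxo-2,5-dihydrofuran-2-yl]-6α,8α-bis(triethylsilyloxy)labd-13(16)-en-18-oate | C=C(CC[C@@H]1[C@@]2(C)CCC[C@@](C)(C(=O)OC)[C@@H]2[C@@H](O[Si](CC)(CC)CC)C[C@@]1(C)O[Si](CC)(CC)CC)[C@@H](C[C@@H]1OC(=O)C=C1C)OO
F5 | step 19 | methyl (14S)-14-hydroxy-15-[(2S)-3-methyl-5-oxo-2,5-dihydrofuran-2-yl]-6α,8α-bis(triethylsilyloxy)labd-13(16)-en-18-oate | C=C(CC[C@@H]1[C@@]2(C)CCC[C@@](C)(C(=O)OC)[C@@H]2[C@@H](O[Si](CC)(CC)CC)C[C@@]1(C)O[Si](CC)(CC)CC)[C@H](C[C@@H]1OC(=O)C=C1C)O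
F6 | step 19 | methyl 15-[(2S)-3-methyl-5-oxo-2,5-dihydrofuran-2-yl]-14-oxo-6α,8α-bis(triethylsilyloxy)labd-13(16)-en-18-oate | C=C(CC[C@@H]1[C@@]2(C)CCC[C@@](C)(C(=O)OC)[C@@H]2[C@@H](O[Si](CC)(CC)CC)C[C@@]1(C)O[Si](CC)(CC)CC)C(=O)C[C@@H]1OC(=O)C=C1C
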